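## Retrosynthetic overview

- **Feature.** Justin C is an acyclic 1,4-diarylbutane. Its only stereo-elements are the adjacent CH centres C8 and C8′, both R (C7/C7′ = ArCH2, C9/C9′ = CH2OAc, primes = syringyl half). Each centre carries a one-carbon arm, so both arms can be grown with retention from boron atoms placed on C8 and C8′.
- **Late disconnections.** 13 ⇒ (O-benzyl, O-acetyl) 1,4-diol 11 ⇒ (C8–C9 and C8′–C9′, double CH2 insertion into C–B) vicinal bis(boronate) 9 ⇒ (C8–B and C8′–B, enantioselective syn-diboration) E-alkene 6 + B2cat2 7.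
- **Early disconnections.** 6 ⇒ (C7–C8, sp2–sp3 Suzuki coupling) E-alkenylboronate 4 + veratryl chloride 5. 4 ⇒ (C8=C8′, cross-metathesis) O-benzyl methoxyeugenol 2 + vinyl-Bpin 3. This stereodefined sequence is preferred to a statistical metathesis of two allylarenes because 6 must be geometrically pure.
- **Rings.** None is formed. The veratryl and syringyl benzene rings are bought intact, and the dioxaborole/dioxaborolane rings are spectators on boron.

Key step: step 4

Assumption: the sense of induction of Quinap cannot be fixed on paper for 6, so (S)-Quinap is written, the configuration of 9 is to be checked by correlation on an oxidised aliquot, and the commercial (R)-antipode is used instead if the (2S,3S) series is found.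

## Route

Step 1
Reactants: 1 4-allyl-2,6-dimethoxyphenol (methoxyeugenol)
Product: 2 5-allyl-2-(benzyloxy)-1,3-dimethoxybenzene
Conditions: BnBr, K2CO3, DMF, 23 → 50 °C
Reagents that add atoms: benzyl bromide, BrCc1ccccc1
Why: Williamson etherification of the phenoxide masks the acidic, oxidisable syringyl OH through the Ru, Pd, Rh, organolithium and peroxide steps as a group that leaves by neutral hydrogenolysis at the end.

Step 2
Reactants: 2 5-allyl-2-(benzyloxy)-1,3-dimethoxybenzene; 3 4,4,5,5-tetramethyl-2-vinyl-1,3,2-dioxaborolane (vinylboronic acid pinacol ester)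
Product: 4 2-[(E)-3-[4-(benzyloxy)-3,5-dimethoxyphenyl]prop-1-en-1-yl]-4,4,5,5-tetramethyl-1,3,2-dioxaborolane
Conditions: Hoveyda–Grubbs II (3 mol %), 1,4-benzoquinone (10 mol %), 3 (2 equiv), CH2Cl2, 40 °C
Reagents that add atoms: none
Why: Olefin cross-metathesis of a fast-reacting allylarene with vinyl-Bpin, which homodimerises only slowly, should favour the cross product, the bulky Bpin group favours the E-alkenylboronate, and benzoquinone intercepts Ru–H species that would move the double bond into conjugation.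

Step 3
Reactants: 4 the E-alkenylboronate from step 2; 5 4-(chloromethyl)-1,2-dimethoxybenzene (3,4-dimethoxybenzyl chloride, cold-stored batch, 1.3 equiv)
Product: 6 (E)-1-[4-(benzyloxy)-3,5-dimethoxyphenyl]-4-(3,4-dimethoxyphenyl)but-2-ene
Conditions: Pd(OAc)2 (3 mol %), SPhos (6 mol %), K3PO4, THF/H2O (10:1), 50 °C
Reagents that add atoms: none
Why: Suzuki–Miyaura sp2–sp3 coupling (benzylic C–Cl oxidative addition, transmetalation and reductive elimination with retention of the alkenyl geometry, no β-hydrogen on benzyl-Pd) should carry the E geometry of 4 into the C7–C8 bond-forming product 6.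

Step 4
Reactants: 6 (E)-1-[4-(benzyloxy)-3,5-dimethoxyphenyl]-4-(3,4-dimethoxyphenyl)but-2-ene; 7 bis(catecholato)diboron (1.2 equiv)
Product: 9 2,2′-[(2R,3R)-1-[4-(benzyloxy)-3,5-dimethoxyphenyl]-4-(3,4-dimethoxyphenyl)butane-2,3-diyl]bis(4,4,5,5-tetramethyl-1,3,2-dioxaborolane), via 2,2′-[(2R,3R)-1-[4-(benzyloxy)-3,5-dimethoxyphenyl]-4-(3,4-dimethoxyphenyl)butane-2,3-diyl]bis(1,3,2-benzodioxaborole) 8 (not isolated)
Conditions: (nbd)Rh(acac) (5 mol %), (S)-Quinap (5 mol %), THF, 23 °C; then pinacol (4 equiv), THF, 23 °C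
Reagents that add atoms: pinacol, CC(C)(O)C(C)(C)O
Why: The B–B bond of 7 adds oxidatively to the Quinap–Rh(I) complex, the alkene of 6 inserts into one Rh–B bond and C–B reductive elimination closes the cycle, so both boryl groups reach C8 and C8′ from the same face (syn addition); pinacol then displaces catechol at boron without touching the C–B bonds. The closest known reaction type is the Rh(I)/Quinap-catalysed enantioselective diboration of unconjugated trans-1,2-disubstituted alkenes with B2cat2, the class to which the 1,2-bis(arylmethyl)ethene 6 belongs. No ring is closed and no skeletal C–C bond is made; only the C8–B and C8′–B bonds form. The relative configuration (threo) follows from E geometry plus syn addition, and the absolute configuration (8R,8′R) from the P,N-ligand, which distinguishes the enantiotopic faces of the trans-alkene. The step needs enantioface selectivity only: regiochemistry is void because both alkene carbons receive boron, the two CH2Ar substituents are sterically alike so that either in-plane orientation of 6 on the metal leads to the same enantiomer, and the arenes and ethers are inert. Fast reductive elimination from the electron-poor catecholatoboryl–Rh species at 23 °C should keep β-hydride elimination towards the benzylic C7/C7′ hydrogens in check.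

Step 5
Reactants: 9 the (2R,3R)-bis(pinacol boronate) from step 4
Product: 10 2,2′-[(2R,3R)-2-[4-(benzyloxy)-3,5-dimethoxybenzyl]-3-(3,4-dimethoxybenzyl)butane-1,4-diyl]bis(4,4,5,5-tetramethyl-1,3,2-dioxaborolane)
Conditions: BrCH2Cl (6 equiv), n-BuLi (5 equiv, added last, dropwise), THF, −78 → 23 °C
Reagents that add atoms: bromochloromethane, ClCBr
Why: Double Matteson homologation with LiCH2Cl made in situ forms an ate complex at each boron at −78 °C, and on warming each secondary alkyl group migrates from B to CH2 with loss of chloride and retention at C8 and C8′, while surplus carbenoid decomposes before migration and so limits repeated insertion.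

Step 6
Reactants: 10 the homologated (2R,3R)-bis(pinacol boronate)
Product: 11 (2R,3R)-2-[4-(benzyloxy)-3,5-dimethoxybenzyl]-3-(3,4-dimethoxybenzyl)butane-1,4-diol
Conditions: 30 % H2O2, 3 M NaOH, THF, 0 → 23 °C
Reagents that add atoms: hydrogen peroxide, OO
Why: Hydroperoxide oxidation of the primary alkylboronates (B→O 1,2-migration, then hydrolysis) turns C9–B and C9′–B into C–OH, with the stereocentres one carbon away from the reacting atoms and therefore untouched.

Step 7
Reactants: 11 the (2R,3R)-1,4-diol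
Product: 12 (2R,3R)-2-[4-(benzyloxy)-3,5-dimethoxybenzyl]-3-(3,4-dimethoxybenzyl)butane-1,4-diyl diacetate
Conditions: Ac2O, pyridine, DMAP (cat.), CH2Cl2, 23 °C
Reagents that add atoms: acetic anhydride, CC(=O)OC(C)=O
Why: DMAP-catalysed acylation of two unhindered primary alcohols, done while the phenol is still benzylated so that only C9–OH and C9′–OH are acetylated.

Step 8
Reactants: 12 the O-benzyl diacetate
Product: 13 Justin C, (2R,3R)-2-(3,4-dimethoxybenzyl)-3-(4-hydroxy-3,5-dimethoxybenzyl)butane-1,4-diyl diacetate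
Conditions: H2 (1 atm), 10 % Pd/C, EtOAc, 23 °C
Reagents that add atoms: none
Why: Catalytic hydrogenolysis cleaves only the benzylic C–O bond of the aryl benzyl ether under neutral conditions, which leaves the primary acetates, the aryl methyl ethers, the C7/C7′ benzylic C–C bonds and both stereocentres intact.

## Compound list

1 | 4-allyl-2,6-dimethoxyphenol (methoxyeugenol) | C=CCc1cc(OC)c(O)c(OC)c1 | starting material
2 | 5-allyl-2-(benzyloxy)-1,3-dimethoxybenzene | C=CCc1cc(OC)c(OCc2ccccc2)c(OC)c1 | intermediate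
3 | 4,4,5,5-tetramethyl-2-vinyl-1,3,2-dioxaborolane | C=CB1OC(C)(C)C(C)(C)O1 | starting material
4 | 2-[(E)-3-[4-(benzyloxy)-3,5-dimethoxyphenyl]prop-1-en-1-yl]-4,4,5,5-tetramethyl-1,3,2-dioxaborolane | COc1cc(C/C=C/B2OC(C)(C)C(C)(C)O2)cc(OC)c1OCc1ccccc1 | intermediate
5 | 4-(chloromethyl)-1,2-dimethoxybenzene (3,4-dimethoxybenzyl chloride) | COc1ccc(CCl)cc1OC | starting material
6 | (E)-1-[4-(benzyloxy)-3,5-dimethoxyphenyl]-4-(3,4-dimethoxyphenyl)but-2-ene | COc1ccc(C/C=C/Cc2cc(OC)c(OCc3ccccc3)c(OC)c2)cc1OC | intermediate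
7 | bis(catecholato)diboron | B1(Oc2ccccc2O1)B1Oc2ccccc2O1 | starting material
8 | 2,2′-[(2R,3R)-1-[4-(benzyloxy)-3,5-dimethoxyphenyl]-4-(3,4-dimethoxyphenyl)butane-2,3-diyl]bis(1,3,2-benzodioxaborole) | COc1ccc(C[C@@H](B2Oc3ccccc3O2)[C@H](B2Oc3ccccc3O2)Cc2cc(OC)c(OCc3ccccc3)c(OC)c2)cc1OC | intermediate (not isolated)
9 | 2,2′-[(2R,3R)-1-[4-(benzyloxy)-3,5-dimethoxyphenyl]-4-(3,4-dimethoxyphenyl)butane-2,3-diyl]bis(4,4,5,5-tetramethyl-1,3,2-dioxaborolane) | COc1ccc(C[C@@H](B2OC(C)(C)C(C)(C)O2)[C@H](B2OC(C)(C)C(C)(C)O2)Cc2cc(OC)c(OCc3ccccc3)c(OC)c2)cc1OC | intermediate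
10 | 2,2′-[(2R,3R)-2-[4-(benzyloxy)-3,5-dimethoxybenzyl]-3-(3,4-dimethoxybenzyl)butane-1,4-diyl]bis(4,4,5,5-tetramethyl-1,3,2-dioxaborolane) | COc1ccc(C[C@@H](CB2OC(C)(C)C(C)(C)O2)[C@H](CB2OC(C)(C)C(C)(C)O2)Cc2cc(OC)c(OCc3ccccc3)c(OC)c2)cc1OC | intermediate
11 | (2R,3R)-2-[4-(benzyloxy)-3,5-dimethoxybenzyl]-3-(3,4-dimethoxybenzyl)butane-1,4-diol | COc1ccc(C[C@@H](CO)[C@H](CO)Cc2cc(OC)c(OCc3ccccc3)c(OC)c2)cc1OC | intermediate
12 | (2R,3R)-2-[4-(benzyloxy)-3,5-dimethoxybenzyl]-3-(3,4-dimethoxybenzyl)butane-1,4-diyl diacetate | COc1ccc(C[C@@H](COC(C)=O)[C@H](COC(C)=O)Cc2cc(OC)c(OCc3ccccc3)c(OC)c2)cc1OC | intermediate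
13 | Justin C, (2R,3R)-2-(3,4-dimethoxybenzyl)-3-(4-hydroxy-3,5-dimethoxybenzyl)butane-1,4-diyl diacetate | COc1ccc(C[C@@H](COC(C)=O)[C@H](COC(C)=O)Cc2cc(OC)c(O)c(OC)c2)cc1OC | target

## Counts

- Total step count: 8
- Longest linear sequence: 8 steps (1 → 13)

## Steps most likely to fail

**Step 4.** After borylrhodation the secondary alkyl-Rh species may undergo β-hydride elimination towards the benzylic C7/C7′ hydrogens faster than C–B reductive elimination. That would cause chain walking and hydroboration-type consumption of the alkene. Facial discrimination between two remote, flat CH2Ar groups may also be insufficient.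

The fallback gives up catalytic enantiocontrol and keeps only the stereospecific syn addition.
- From 6, transition-metal-free diboration with bis(pinacolato)diboron activated by methoxide (Cs2CO3 cat., MeOH, THF, 70 °C) cannot form a metal hydride. It should give the threo bis(boronate) as the racemate, that is 9 together with its enantiomer, the (2S,3S)-bis(pinacol boronate) F1.
- Steps 5 and 6 on the racemate give 10 and 11 together with the (2S,3S)-homologated bis(pinacol boronate) F2 and the (2S,3S)-1,4-diol F3.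
- Esterification with (S)-2-methoxy-2-phenylacetic acid (DCC, DMAP, CH2Cl2) turns the pair into two diastereomers, the (2R,3R)-diol bis[(S)-methoxy(phenyl)acetate] F4 and the (2S,3S)-diol bis[(S)-methoxy(phenyl)acetate] F5.
- These are separated by chromatography or crystallisation and assigned by crystallography.
- Methanolysis of F4 (K2CO3, MeOH) returns 11, where the route is rejoined.

**Step 5.** The second carbenoid capture may stall because the two secondary boronates are vicinal and crowded. n-BuLi may attack boron in competition with Li/Br exchange, or the new primary boronate may take up a further CH2.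

The fallback replaces the fleeting carbenoid by a stable nucleophile that can be used in excess and followed by 11B NMR.
- From 9, double Zweifel olefination (vinylmagnesium bromide, THF/DMSO; I2; NaOMe, MeOH) exchanges each C–B for C–CH=CH2 with retention. This gives (3S,4S)-3-[4-(benzyloxy)-3,5-dimethoxybenzyl]-4-(3,4-dimethoxybenzyl)hexa-1,5-diene F6.
- Lemieux–Johnson cleavage (OsO4 cat., NaIO4, 2,6-lutidine, dioxane/H2O) gives (2R,3R)-2-[4-(benzyloxy)-3,5-dimethoxybenzyl]-3-(3,4-dimethoxybenzyl)butanedial F7.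
- F7 is reduced at once (NaBH4, MeOH, 0 °C), before it can epimerise, and the route is rejoined at 11. Steps 5 and 6 are bypassed.

**Step 3.** Solvolysis and homocoupling of the electron-rich benzylic chloride, or protodeboronation of 4, may outrun the cross-coupling. Pd–H species may also shift the skipped double bond into conjugation and erode the geometric purity on which step 4 depends.

The fallback builds the C8=C8′ bond itself by a metal-free, E-selective olefination and also bypasses step 2.
- From 2, Lemieux–Johnson cleavage (OsO4 cat., NaIO4, 2,6-lutidine, dioxane/H2O) gives 2-[4-(benzyloxy)-3,5-dimethoxyphenyl]acetaldehyde F8.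
- Separately, commercial 2-(3,4-dimethoxyphenyl)ethanol is converted by Mitsunobu reaction with 1-phenyl-1H-tetrazole-5-thiol (PPh3, DIAD, THF) into 5-{[2-(3,4-dimethoxyphenyl)ethyl]sulfanyl}-1-phenyl-1H-tetrazole F9.
- F9 is oxidised (H2O2, ammonium molybdate, EtOH) to 5-{[2-(3,4-dimethoxyphenyl)ethyl]sulfonyl}-1-phenyl-1H-tetrazole F10.
- Julia–Kocienski olefination (KHMDS, DME, −60 °C, then F8) should give the E-alkene, and the route is rejoined at 6.

## Further compounds

F1 | step 4 | 2,2′-[(2S,3S)-1-[4-(benzyloxy)-3,5-dimethoxyphenyl]-4-(3,4-dimethoxyphenyl)butane-2,3-diyl]bis(4,4,5,5-tetramethyl-1,3,2-dioxaborolane) | COc1ccc(C[C@H](B2OC(C)(C)C(C)(C)O2)[C@@H](B2OC(C)(C)C(C)(C)O2)Cc2cc(OC)c(OCc3ccccc3)c(OC)c2)cc1OC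
F2 | step 4 | 2,2′-[(2S,3S)-2-[4-(benzyloxy)-3,5-dimethoxybenzyl]-3-(3,4-dimethoxybenzyl)butane-1,4-diyl]bis(4,4,5,5-tetramethyl-1,3,2-dioxaborolane) | COc1ccc(C[C@H](CB2OC(C)(C)C(C)(C)O2)[C@@H](CB2OC(C)(C)C(C)(C)O2)Cc2cc(OC)c(OCc3ccccc3)c(OC)c2)cc1OC
F3 | step 4 | (2S,3S)-2-[4-(benzyloxy)-3,5-dimethoxybenzyl]-3-(3,4-dimethoxybenzyl)butane-1,4-diol | COc1ccc(C[C@H](CO)[C@@H](CO)Cc2cc(OC)c(OCc3ccccc3)c(OC)c2)cc1OC
F4 | step 4 | (2R,3R)-2-[4-(benzyloxy)-3,5-dimethoxybenzyl]-3-(3,4-dimethoxybenzyl)butane-1,4-diyl bis[(2S)-2-methoxy-2-phenylacetate] | COc1ccc(C[C@@H](COC(=O)[C@@H](OC)c2ccccc2)[C@H](COC(=O)[C@@H](OC)c2ccccc2)Cc2cc(OC)c(OCc3ccccc3)c(OC)c2)cc1OC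
F5 | step 4 | (2S,3S)-2-[4-(benzyloxy)-3,5-dimethoxybenzyl]-3-(3,4-dimethoxybenzyl)butane-1,4-diyl bis[(2S)-2-methoxy-2-phenylacetate] | COc1ccc(C[C@H](COC(=O)[C@@H](OC)c2ccccc2)[C@@H](COC(=O)[C@@H](OC)c2ccccc2)Cc2cc(OC)c(OCc3ccccc3)c(OC)c2)cc1OC
F6 | step 5 | (3S,4S)-3-[4-(benzyloxy)-3,5-dimethoxybenzyl]-4-(3,4-dimethoxybenzyl)hexa-1,5-diene | COc1ccc(C[C@@H](C=C)[C@H](C=C)Cc2cc(OC)c(OCc3ccccc3)c(OC)c2)cc1OC
F7 | step 5 | (2R,3R)-2-[4-(benzyloxy)-3,5-dimethoxybenzyl]-3-(3,4-dimethoxybenzyl)butanedial | COc1ccc(C[C@@H](C=O)[C@H](C=O)Cc2cc(OC)c(OCc3ccccc3)c(OC)c2)cc1OC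
F8 | step 3 | 2-[4-(benzyloxy)-3,5-dimethoxyphenyl]acetaldehyde | O=CCc1cc(OC)c(OCc2ccccc2)c(OC)c1
F9 | step 3 | 5-{[2-(3,4-dimethoxyphenyl)ethyl]sulfanyl}-1-phenyl-1H-tetrazole | COc1ccc(CCSc2nnnn2-c2ccccc2)cc1OC
F10 | step 3 | 5-{[2-(3,4-dimethoxyphenyl)ethyl]sulfonyl}-1-phenyl-1H-tetrazole | COc1ccc(CCS(=O)(=O)c2nnnn2-c2ccccc2)cc1OC
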